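Drimane numbering: ring A = C1–C5, C10; ring B = C5–C10; C11 and C12 are the formyl carbons on C9 and C8. Ring B is read as a masked Diels–Alder adduct: with its alkene shifted from C7=C8 to C6=C7, C8–C9 and C5–C10 are the two bonds of a [4+2] between an (E,E)-diene (C5–C8) and an (E)-enal (C9=C10, activated by C11). One intramolecular cycloaddition of a linear trienal thus closes rings A and B and sets C5, C9 and C10 from the single carbinol centre C1, which already carries the 4-methoxycinnamate. The alkene is moved back into conjugation with C12 at the end.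

Key step: step 9

Assumption: 4-cyano-2,2-dimethylbutanal (1) is taken as purchasable; it is the one-step cyanoethylation product of isobutyraldehyde.

Step 1
Reactants: 1 4-cyano-2,2-dimethylbutanal; 2 triethyl (E)-4-phosphonocrotonate
Product: 3 ethyl (2E,4E)-8-cyano-6,6-dimethylocta-2,4-dienoate
Conditions: LiN(SiMe3)2, THF, −78 → 0 °C
Reagents that add atoms: none
Why: Horner–Wadsworth–Emmons olefination of a non-enolisable aldehyde with the crotonate phosphonate anion should give the (2E,4E)-dienoate, the nitrile being inert.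

Step 2
Reactants: 3 ethyl (2E,4E)-8-cyano-6,6-dimethylocta-2,4-dienoate
Product: 5 (5E,7E)-9-hydroxy-4,4-dimethylnona-5,7-dienal, via hydroxy aldimine 4 (not isolated)
Conditions: i-Bu2AlH (3.5 equiv), CH2Cl2, −78 °C; aq. KNaC4H4O6, then dilute aq. tartaric acid, rt
Reagents that add atoms: water, O
Why: Aluminium hydride reduction takes the dienoate 1,2 to the allylic alcohol and stops the nitrile at the N-aluminio aldimine, which hydrolyses on work-up to the aldehyde.

Step 3
Reactants: 5 (5E,7E)-9-hydroxy-4,4-dimethylnona-5,7-dienal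
Product: 6 (5E,7E)-9-[(tert-butyldimethylsilyl)oxy]-4,4-dimethylnona-5,7-dienal
Conditions: TBSCl, imidazole, CH2Cl2, 0 °C → rt
Reagents that add atoms: tert-butyldimethylsilyl chloride, CC(C)(C)[Si](C)(C)Cl
Why: Standard silylation of the primary dienylic alcohol, which must outlast the C11 silyl ether introduced later.

Step 4
Reactants: 7 but-2-yn-1-ol
Product: 8 (but-2-yn-1-yloxy)triethylsilane
Conditions: TESCl, imidazole, CH2Cl2, 0 °C
Reagents that add atoms: chlorotriethylsilane, CC[Si](Cl)(CC)CC
Why: Standard silylation; the triethylsilyl ether is chosen because it can later be oxidised directly to the aldehyde in the presence of the tert-butyldimethylsilyl ether.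

Step 5
Reactants: 8 (but-2-yn-1-yloxy)triethylsilane
Product: 10 triethyl{[(E)-3-iodobut-2-en-1-yl]oxy}silane, via alkenylzirconocene chloride 9 (not isolated)
Conditions: Cp2Zr(H)Cl (2 equiv), THF, 50 °C; then I2, 0 °C
Reagents that add atoms: iodine, II
Why: syn-Hydrozirconation under equilibrating conditions (excess hydride, warm THF) should place zirconium on the less hindered methyl-bearing carbon, and iodinolysis with retention then gives the (E)-iodoalkene.

Step 6
Reactants: 10 triethyl{[(E)-3-iodobut-2-en-1-yl]oxy}silane; 6 (5E,7E)-9-[(tert-butyldimethylsilyl)oxy]-4,4-dimethylnona-5,7-dienal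
Product: 13 (2E,4R,8E,10E)-12-[(tert-butyldimethylsilyl)oxy]-3,7,7-trimethyl-1-[(triethylsilyl)oxy]dodeca-2,8,10-trien-4-ol, via alkenyllithium 11 (not isolated), via dialkenylzinc 12 (not isolated)
Conditions: 10 (2.2 equiv), t-BuLi (4.4 equiv), Et2O, −78 °C; ZnBr2 (1.1 equiv), −78 → 0 °C; N,N,N′,N′-tetraethylethylenediamine; (2S)-(−)-3-exo-(morpholino)isoborneol [(−)-MIB, 10 mol %], hexanes, 0 °C; then 6
Reagents that add atoms: none
Why: Iodine–lithium exchange and transmetalation to zinc (both with retention) give a dialkenylzinc that adds to the aldehyde in an amino-alcohol-catalysed asymmetric organozinc addition; (−)-MIB should direct alkenyl transfer to the Si face, which makes the new carbinol centre (drimane C1) R, while the diamine sequesters the lithium halides that drive the racemic background reaction.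

Step 7
Reactants: 13 (2E,4R,8E,10E)-12-[(tert-butyldimethylsilyl)oxy]-3,7,7-trimethyl-1-[(triethylsilyl)oxy]dodeca-2,8,10-trien-4-ol; 14 (E)-4-methoxycinnamic acid
Product: 15 (2E,4R,8E,10E)-12-[(tert-butyldimethylsilyl)oxy]-3,7,7-trimethyl-1-[(triethylsilyl)oxy]dodeca-2,8,10-trien-4-yl (E)-4-methoxycinnamate
Conditions: EDC·HCl, DMAP, CH2Cl2, 0 °C → rt
Reagents that add atoms: none
Why: Steglich-type carbodiimide esterification of the open-chain allylic alcohol installs the final ester before C1 becomes a hindered decalin position; the C–O bond of the stereocentre is not touched.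

Step 8
Reactants: 15 (2E,4R,8E,10E)-12-[(tert-butyldimethylsilyl)oxy]-3,7,7-trimethyl-1-[(triethylsilyl)oxy]dodeca-2,8,10-trien-4-yl (E)-4-methoxycinnamate
Product: 16 (2E,4R,8E,10E)-12-[(tert-butyldimethylsilyl)oxy]-3,7,7-trimethyl-1-oxododeca-2,8,10-trien-4-yl (E)-4-methoxycinnamate
Conditions: (COCl)2, DMSO, CH2Cl2, −78 → −40 °C; Et3N, −78 → 0 °C
Reagents that add atoms: none
Why: Under Swern conditions a primary triethylsilyl ether is converted through the alkoxysulfonium ion directly into the aldehyde, while the tert-butyldimethylsilyl ether and the ester should stay intact and the E geometry is kept.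

Step 9
Reactants: 16 (2E,4R,8E,10E)-12-[(tert-butyldimethylsilyl)oxy]-3,7,7-trimethyl-1-oxododeca-2,8,10-trien-4-yl (E)-4-methoxycinnamate
Product: 17 1β-[(E)-4-methoxycinnamoyloxy]-12-(tert-butyldimethylsilyloxy)drim-6-en-11-al (5α-H, 8α-H, 9α-H, 10β-CH3)
Conditions: Me2AlCl (2.2 equiv), CH2Cl2, −78 → 0 °C
Reagents that add atoms: none
Why: Me2AlCl binds the formyl oxygen and the (E)-enal adds across the (E,E)-diene in a concerted, asynchronous type 1 intramolecular Diels–Alder reaction (C5–C10 leading, C8–C9 completing), the closest known reaction type being the aluminium-Lewis-acid-promoted cyclisation of 2,8,10-undecatrienals to trans-fused octalins. Ring B closes by the [4+2] itself (bonds C8–C9 and C5–C10), and ring A closes through the same C5–C10 bond across the four-carbon tether C1–C4 in a chair-like array, giving the fused six/six system. The cis relation of the C9 formyl group and the C10 methyl group follows stereospecifically from the (E)-enal; the trans ring fusion follows from the endo transition state with the complexed formyl group under the diene; and C8 follows from the (E,E)-diene. The absolute sense comes from C1, whose acyloxy group should sit pseudo-equatorial and antiperiplanar to the forming C5–C10 bond (Felkin–Anh-type alignment), which corresponds to 1β-O with 10β-CH3. The step needs endo over exo selectivity and one enal face over the other; Lewis acid complexation, the fixed olefin geometries, the gem-dimethyl group (Thorpe–Ingold effect) and the C1 substituent are meant to secure them, the second equivalent of Me2AlCl being taken up by the ester carbonyl.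

Step 10
Reactants: 17 1β-[(E)-4-methoxycinnamoyloxy]-12-(tert-butyldimethylsilyloxy)drim-6-en-11-al
Product: 18 1β-[(E)-4-methoxycinnamoyloxy]-12-(tert-butyldimethylsilyloxy)-11,11-dimethoxydrim-6-ene (8α-H, 9α-H)
Conditions: MeOSiMe3 (3 equiv), Me3SiOTf (5 mol %), CH2Cl2, −78 → −40 °C; pyridine quench
Reagents that add atoms: methoxytrimethylsilane, CO[Si](C)(C)C
Why: Aprotic silyl-triflate-catalysed acetalisation masks C11 so that C9–H is no longer acidic in the later base step, and the absence of protic acid should spare the silyl ether.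

Step 11
Reactants: 18 1β-[(E)-4-methoxycinnamoyloxy]-12-(tert-butyldimethylsilyloxy)-11,11-dimethoxydrim-6-ene
Product: 19 1β-[(E)-4-methoxycinnamoyloxy]-11,11-dimethoxydrim-6-en-12-ol (8α-H, 9α-H)
Conditions: Bu4NF, AcOH, THF, 0 °C → rt
Reagents that add atoms: none
Why: Buffered fluoride desilylation frees the C12 alcohol without touching the acetal or the hindered ester.

Step 12
Reactants: 19 1β-[(E)-4-methoxycinnamoyloxy]-11,11-dimethoxydrim-6-en-12-ol
Product: 21 1β-[(E)-4-methoxycinnamoyloxy]-11,11-dimethoxydrim-7-en-12-al (9α-H), via deconjugated 12-aldehyde 20 (not isolated)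
Conditions: DMP, NaHCO3, CH2Cl2, 0 °C → rt; then DBU (0.5 equiv), rt
Reagents that add atoms: none
Why: Periodinane oxidation gives the β,γ-unsaturated aldehyde, whose doubly activated C8–H is removed by DBU; protonation of the dienolate at C6 should give the conjugated trisubstituted enal (thermodynamic product), erasing C8 while the acetal-bearing C9 cannot enolise.

Step 13
Reactants: 21 1β-[(E)-4-methoxycinnamoyloxy]-11,11-dimethoxydrim-7-en-12-al
Product: 22 1β-[(E)-4-methoxycinnamoyloxy]drim-7-ene-11,12-dial, i.e. (1R,4aS,8R,8aS)-7,8-diformyl-4,4,8a-trimethyl-1,2,3,4,4a,5,8,8a-octahydronaphthalen-1-yl (E)-3-(4-methoxyphenyl)prop-2-enoate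
Conditions: p-TsOH·H2O (10 mol %), acetone/H2O 10:1, 0 °C → rt
Reagents that add atoms: water, O
Why: Mild acid hydrolysis of the dimethyl acetal releases the C11 formyl group; base is avoided because the C9 centre of the 1,4-dialdehyde epimerises under basic conditions.

Compound list
1 | 4-cyano-2,2-dimethylbutanal | N#CCCC(C)(C)C=O | starting material
2 | triethyl (E)-4-phosphonocrotonate | CCOC(=O)/C=C/CP(=O)(OCC)OCC | starting material
3 | ethyl (2E,4E)-8-cyano-6,6-dimethylocta-2,4-dienoate | CCOC(=O)/C=C/C=C/C(C)(C)CCC#N | intermediate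
4 | (2E,4E)-9-imino-6,6-dimethylnona-2,4-dien-1-ol (hydroxy aldimine) | N=CCCC(C)(C)/C=C/C=C/CO | intermediate (not isolated)
5 | (5E,7E)-9-hydroxy-4,4-dimethylnona-5,7-dienal | O=CCCC(C)(C)/C=C/C=C/CO | intermediate
6 | (5E,7E)-9-[(tert-butyldimethylsilyl)oxy]-4,4-dimethylnona-5,7-dienal | O=CCCC(C)(C)/C=C/C=C/CO[Si](C)(C)C(C)(C)C | intermediate
7 | but-2-yn-1-ol | CC#CCO | starting material
8 | (but-2-yn-1-yloxy)triethylsilane | CC#CCO[Si](CC)(CC)CC | intermediate
9 | chloridobis(cyclopentadienyl)[(E)-4-(triethylsilyloxy)but-2-en-2-yl]zirconium (Zr trans to CH2O) | C/C(=C\CO[Si](CC)(CC)CC)[Zr+2]Cl.[cH-]1cccc1.[cH-]1cccc1 | intermediate (not isolated)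
10 | triethyl{[(E)-3-iodobut-2-en-1-yl]oxy}silane | C/C(I)=C\CO[Si](CC)(CC)CC | intermediate
11 | [(Z)-4-(triethylsilyloxy)but-2-en-2-yl]lithium (Li trans to CH2O, geometry of 10 retained) | C/C([Li])=C\CO[Si](CC)(CC)CC | intermediate (not isolated)
12 | bis[(E)-4-(triethylsilyloxy)but-2-en-2-yl]zinc (Zn trans to CH2O) | C/C(=C\CO[Si](CC)(CC)CC)[Zn]/C(C)=C/CO[Si](CC)(CC)CC | intermediate (not isolated)
13 | (2E,4R,8E,10E)-12-[(tert-butyldimethylsilyl)oxy]-3,7,7-trimethyl-1-[(triethylsilyl)oxy]dodeca-2,8,10-trien-4-ol | CC[Si](CC)(CC)OC/C=C(\C)[C@H](O)CCC(C)(C)/C=C/C=C/CO[Si](C)(C)C(C)(C)C | intermediate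
14 | (E)-4-methoxycinnamic acid | COc1ccc(/C=C/C(=O)O)cc1 | starting material
15 | (2E,4R,8E,10E)-12-[(tert-butyldimethylsilyl)oxy]-3,7,7-trimethyl-1-[(triethylsilyl)oxy]dodeca-2,8,10-trien-4-yl (E)-4-methoxycinnamate | CC[Si](CC)(CC)OC/C=C(\C)[C@H](OC(=O)/C=C/c1ccc(OC)cc1)CCC(C)(C)/C=C/C=C/CO[Si](C)(C)C(C)(C)C | intermediate
16 | (2E,4R,8E,10E)-12-[(tert-butyldimethylsilyl)oxy]-3,7,7-trimethyl-1-oxododeca-2,8,10-trien-4-yl (E)-4-methoxycinnamate | O=C/C=C(\C)[C@H](OC(=O)/C=C/c1ccc(OC)cc1)CCC(C)(C)/C=C/C=C/CO[Si](C)(C)C(C)(C)C | intermediate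
17 | 1β-[(E)-4-methoxycinnamoyloxy]-12-(tert-butyldimethylsilyloxy)drim-6-en-11-al (5α-H, 8α-H, 9α-H, 10β-CH3) | COc1ccc(/C=C/C(=O)O[C@@H]2CCC(C)(C)[C@@H]3C=C[C@H](CO[Si](C)(C)C(C)(C)C)[C@H](C=O)[C@@]23C)cc1 | intermediate
18 | 1β-[(E)-4-methoxycinnamoyloxy]-12-(tert-butyldimethylsilyloxy)-11,11-dimethoxydrim-6-ene | COc1ccc(/C=C/C(=O)O[C@@H]2CCC(C)(C)[C@@H]3C=C[C@H](CO[Si](C)(C)C(C)(C)C)[C@H](C(OC)OC)[C@@]23C)cc1 | intermediate
19 | 1β-[(E)-4-methoxycinnamoyloxy]-11,11-dimethoxydrim-6-en-12-ol | COc1ccc(/C=C/C(=O)O[C@@H]2CCC(C)(C)[C@@H]3C=C[C@H](CO)[C@H](C(OC)OC)[C@@]23C)cc1 | intermediate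
20 | 1β-[(E)-4-methoxycinnamoyloxy]-11,11-dimethoxydrim-6-en-12-al (8α-H) | COc1ccc(/C=C/C(=O)O[C@@H]2CCC(C)(C)[C@@H]3C=C[C@H](C=O)[C@H](C(OC)OC)[C@@]23C)cc1 | intermediate (not isolated)
21 | 1β-[(E)-4-methoxycinnamoyloxy]-11,11-dimethoxydrim-7-en-12-al | COc1ccc(/C=C/C(=O)O[C@@H]2CCC(C)(C)[C@@H]3CC=C(C=O)[C@H](C(OC)OC)[C@@]23C)cc1 | intermediate
22 | 1β-[(E)-4-methoxycinnamoyloxy]drim-7-ene-11,12-dial | COc1ccc(/C=C/C(=O)O[C@@H]2CCC(C)(C)[C@@H]3CC=C(C=O)[C@H](C=O)[C@@]23C)cc1 | target

Total step count: 13. Longest linear sequence: 11 steps (steps 1–3 and 6–13, from 1 to 22).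

Steps most likely to fail

1. Step 9 (cycloaddition). The β,β-disubstituted enal may react sluggishly. The developing 1,3-diaxial methyl/methyl contact between C4 and C10 may loosen the chair-like endo transition state, so that exo (cis-fused) closure or addition to the other enal face competes. The Lewis acid may also ionise the dienylic silyl ether. Fallback, setting out from 16: the enal is converted with MeOSiMe3 and catalytic Me3SiOTf at −78 °C into its acetal, (2E,4R,8E,10E)-12-[(tert-butyldimethylsilyl)oxy]-1,1-dimethoxy-3,7,7-trimethyldodeca-2,8,10-trien-4-yl (E)-4-methoxycinnamate F1. This is cyclised as its 1-methoxyallyl cation in an ionic Diels–Alder reaction (Me3SiOTf, CH2Cl2, −78 → −40 °C), a much more reactive and strongly endo-selective dienophile. The methoxy group returns to the adduct cation, so the product is acetal 18, where the route is rejoined (step 10 falls away).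

2. Step 6 (asymmetric alkenylation). Ligand-free background addition promoted by residual lithium halide, or a slow catalysed pathway with the α-unbranched aldehyde, may leave 13 with insufficient enantiomeric purity. Fallback, setting out from 13 of any enantiomeric composition (it can also be made by adding alkenyllithium 11 directly to 6): oxidation with DMP gives the enone, (2E,8E,10E)-12-[(tert-butyldimethylsilyl)oxy]-3,7,7-trimethyl-1-[(triethylsilyl)oxy]dodeca-2,8,10-trien-4-one F2. Corey–Bakshi–Shibata reduction with (S)-2-methyl-CBS-oxazaborolidine and catecholborane (toluene, −78 °C; the α-methylalkenyl group acts as the large substituent) should return (4R)-13, where the route is rejoined.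

3. Step 8 (oxidative desilylation). Chloride may displace the allylic alkoxysulfonium ion before the base is added (Corey–Kim-type chlorination). Et3N may also deprotonate the new enal at its γ-position (C1), causing E/Z drift and erosion of the stereocentre. Fallback, setting out from 15: selective methanolysis of the triethylsilyl ether (PPTS, MeOH, 0 °C, the tert-butyldimethylsilyl ether surviving) gives the allylic alcohol, (2E,4R,8E,10E)-12-[(tert-butyldimethylsilyl)oxy]-1-hydroxy-3,7,7-trimethyldodeca-2,8,10-trien-4-yl (E)-4-methoxycinnamate F3. Neutral allylic oxidation with MnO2 in CH2Cl2 then gives enal 16, where the route is rejoined.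

Further compounds
F1 | step 9 | (2E,4R,8E,10E)-12-[(tert-butyldimethylsilyl)oxy]-1,1-dimethoxy-3,7,7-trimethyldodeca-2,8,10-trien-4-yl (E)-4-methoxycinnamate | COC(OC)/C=C(\C)[C@H](OC(=O)/C=C/c1ccc(OC)cc1)CCC(C)(C)/C=C/C=C/CO[Si](C)(C)C(C)(C)C
F2 | step 6 | (2E,8E,10E)-12-[(tert-butyldimethylsilyl)oxy]-3,7,7-trimethyl-1-[(triethylsilyl)oxy]dodeca-2,8,10-trien-4-one | CC[Si](CC)(CC)OC/C=C(\C)C(=O)CCC(C)(C)/C=C/C=C/CO[Si](C)(C)C(C)(C)C
F3 | step 8 | (2E,4R,8E,10E)-12-[(tert-butyldimethylsilyl)oxy]-1-hydroxy-3,7,7-trimethyldodeca-2,8,10-trien-4-yl (E)-4-methoxycinnamate | OC/C=C(\C)[C@H](OC(=O)/C=C/c1ccc(OC)cc1)CCC(C)(C)/C=C/C=C/CO[Si](C)(C)C(C)(C)C
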